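1. The alder run is the neighbour of the ash run: same partner, same catalyst, less substrate. Below it sits the elm run, which differs from alder in substrate alone.

| flask | substrate | partner | catalyst | target | time |
|---|---|---|---|---|---|
| elm | 200 mM | 300 mM | 20.0 mM |  |  |
| cedar | 100 mM | 200 mM | 20.0 mM |  |  |
| alder | 300 mM | 300 mM | 20.0 mM |  |  |
| birch | 200 mM | 300 mM | 20.0 mM | 100 mM |  |
| ash | 410 mM | 300 mM | 20.0 mM |  | 10 min |

| elm run: time / min | elm run: [target] / mM | cedar run: time / min | cedar run: [target] / mM | alder run: time / min | alder run: [target] / mM | birch run: time / min | birch run: [target] / mM |
|---|---|---|---|---|---|---|---|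
| 0.40 | 0 | 0.40 | 1.7 | 0.40 | 1.6 | 0.40 | 98.9 |
| 0.76 | 2.3 | 0.76 | 0 | 0.76 | 1.3 | 0.76 | 101.6 |
| 1.4 | 2.5 | 1.4 | 1.4 | 1.4 | 5.1 | 1.4 | 102.4 |
| 2.8 | 9.7 | 2.8 | 4.6 | 2.8 | 15.2 | 2.8 | 112.3 |
| 5.3 | 31.7 | 5.3 | 12.6 | 5.3 | 42.3 | 5.3 | 129.7 |
| 10 | 69.2 | 10 | 29.7 | 10 | 96.7 | 10 | 166.8 |

(readings scatter by 1 mM)

- Overall: substrate + partner -> target, with catalyst as catalyst.
- Constant volume, constant temperature.
- Readings of a species count what is bound in complexes too.
- "The second partner" is partner.
- An order is taken over about fifteen percent of the charge, up and down.

1. apparent order in [partner] of the starting rate, round the charge of the elm run (the rate where two percent of its substrate have turned into target)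
2. apparent order in [substrate] of the starting rate, round the charge of the elm run (the rate where two percent of its substrate have turned into target) (one fixed amount of target, the same in the runs compared)
3. the cedar run starts with 100 mM less of substrate and of partner than the elm run, and with no target. Compared where both hold the same amount of substrate, once fifteen percent of what the cedar run was charged with has turned into target, is the cedar run faster, slower or alike (within a tenth)?
4. target in the ash run at 10 min, as a share of the substrate charged

2. The elm run starts slowly: it makes 2.5 mM in its first 1.4 min, but 37.5 mM in its last 4.70 min. Added target doesn't seem to matter: by 10 min the birch run has gained 66.8 mM where the elm run has made 69.2 mM. So compare flasks at the same time on the clock.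

3. At 10 min, the alder run has made more target than the elm run, yet a smaller share of its charge: 32.2 % against 34.6 %.

4. Take as zero of the scale the case where every flask turns the same share by the same time. Then target grows in step with the charge, and the order is 1. Define the same-clock order n as the logarithm of the ratio of target at one time, divided by the logarithm of the ratio of substrate charged, all else equal. Read from alder and elm, n is 0.825.

5. Since n is below 1, the share at 10 min falls as substrate rises from the elm charge to the alder charge, with partner and catalyst held. My own reckoning carries alder's share up to the ash charge, with the share scaling as substrate to the power n minus 1, and gives 30.5 %. In the ash run the partner is the limiting reagent, and its charge allows 73.2 %, well above that figure.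

6. The forecast says 30 % (27 % to 33 %), with orders of 0.55 in substrate and 0.4 in partner, and the cedar run slower. Its ground for the low orders: “a faster run gets there earlier, with less catalyst activated”.

7. The ash run gives 29.7 %. The apparent orders of the starting rate are 0.52 in substrate and 0.34 in partner. The cedar run is slower, at 0.79 of the elm rate where both hold the same amount of substrate.

    active catalyst + substrate ⇌ catalyst-substrate complex (8.460 L mol⁻¹ min⁻¹, 6.420 min⁻¹)
    catalyst-substrate complex + partner → target + active catalyst (19.56 L mol⁻¹ min⁻¹)
    catalyst → active catalyst (0.2634 min⁻¹)

From alder to ash, the same measure gives n of 0.735, so you see the share still falling. The slow step from catalyst to active catalyst holds the ash run at 29.7 % instead of 39.7 %. Round the elm charge, the apparent order in substrate at one fixed amount of target is 0.52, and with that step made fast it rises to 0.88.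

The numbers in the tables come from a simulation from invented constants; the scatter is artificial.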